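**Plan**
- Numbering follows the coumarins: the unprimed half (benzene ring A) carries 4,7-dimethoxy-5-methyl and is joined at C8; the primed half (ring B) carries 7'-OH and is joined at C6'. The feature used is that O1 (on C8a) and the 5'-methyl carbon (on C5') flank the C8–C6' axis on opposite rings, so they can be tied together as the two ends of an aryl benzoate.
- Retrosynthesis: both pyranones are cut at O1–C2 and C3=C4 (to a biaryl bis-salicylate plus a two-carbon ylide); the C4a'–C4' carbon is removed (formyl carbon); O1 and the 5'-methyl carbon are reconnected as a lactone; C8–C6' is cut; last the ester C–O.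
- Forward: ester tether, then palladium-catalysed C8–C6' closure of the six-membered lactone, hydride opening and CH2OH to CH3, the C4a' carbon by formylation and oxidation, protecting-group exchange, both pyranone rings closed in one operation, hydrogenolysis.
- Stereochemistry: there is no stereocentre; the only stereogenic element is the C8–C6' axis, which is obtained racemic from an achiral hydride opening.

Key step: step 5

Remark: the target is drawn without an axial descriptor, so the axis is made as the racemate; a chiral hydride in step 6 would be the point at which a single atropisomer could be sought.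

**Route**

Step 1
Reactants: 1 methyl 3,5-dihydroxybenzoate
Product: 2 methyl 3,5-diisopropoxybenzoate
Conditions: 2-bromopropane, K2CO3, DMF, 70 °C
Reagents that add atoms: 2-bromopropane, CC(C)Br
Why: Williamson etherification of both phenols with a secondary bromide under carbonate in a dipolar aprotic solvent; the methyl ester is untouched.

Step 2
Reactants: 2 methyl 3,5-diisopropoxybenzoate
Product: 3 methyl 2-bromo-3,5-diisopropoxybenzoate
Conditions: N-bromosuccinimide, MeCN, 0 °C to rt
Reagents that add atoms: N-bromosuccinimide, O=C1CCC(=O)N1Br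
Why: Electrophilic aromatic bromination, in which C2 (para to one isopropoxy group, ortho to the other) is attacked in preference to C4 squeezed between the two isopropoxy groups, as is usual for 3,5-dialkoxybenzoates.

Step 3
Reactants: 3 methyl 2-bromo-3,5-diisopropoxybenzoate
Product: 4 2-bromo-3,5-diisopropoxybenzoic acid
Conditions: NaOH, MeOH/H2O, 60 °C; then aq. HCl
Reagents that add atoms: sodium hydroxide, [Na+].[OH-]
Why: Ester saponification (acyl substitution by hydroxide), to which the aryl bromide and the isopropyl ethers are inert.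

Step 4
Reactants: 4 2-bromo-3,5-diisopropoxybenzoic acid; 5 methyl 2-hydroxy-4-methoxy-6-methylbenzoate
Product: 7 methyl 2-[(2-bromo-3,5-diisopropoxybenzoyl)oxy]-4-methoxy-6-methylbenzoate, via acid chloride 6 (not isolated)
Conditions: (COCl)2, cat. DMF, CH2Cl2, 0 °C to rt; then 5, Et3N, cat. DMAP, CH2Cl2, rt
Reagents that add atoms: none
Why: Acid chloride formation followed by DMAP-catalysed O-acylation of the hydrogen-bonded phenol (nucleophilic acyl substitution); the hindered methyl ester of 5 does not take part.

Step 5
Reactants: 7 methyl 2-[(2-bromo-3,5-diisopropoxybenzoyl)oxy]-4-methoxy-6-methylbenzoate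
Product: 8 methyl 8,10-diisopropoxy-1-methoxy-3-methyl-6-oxo-6H-benzo[c]chromene-4-carboxylate
Conditions: Pd(OAc)2 (10 mol %), PCy3·HBF4 (20 mol %), K2CO3, anhydrous DMA, 120 °C
Reagents that add atoms: none
Why: Zerovalent palladium formed from Pd(OAc)2 and PCy3 inserts into C6'–Br, carbonate-assisted concerted metalation–deprotonation removes C8–H, and reductive elimination from the seven-membered palladacycle forms the C8–C6' bond. The closest known reaction type is the palladium-catalysed intramolecular direct arylation of aryl 2-halobenzoates to benzo[c]chromen-6-ones. The one ring that closes is the six-membered lactone ring, closed by aryl–aryl bond formation across the pre-formed ester, so the tetra-ortho-substituted bond is made intramolecularly. No stereocentre arises, and the helically twisted lactone axis is expected to equilibrate, so 8 is racemic. The step needs site selectivity on ring A and chemoselectivity of the arylpalladium species: the ester oxygen on C8a has C8 as its only free ortho carbon (C4a bears the methyl ester), and C8–H lies between two oxygen substituents and is the most acidic arene hydrogen. Isopropyl ethers are used on ring B because an O-benzyl group on C7' would offer its own phenyl C–H to the palladium on C6' through a more flexible ether tether, whereas isopropyl has only unactivated C(sp3)–H bonds.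

Step 6
Reactants: 8 methyl 8,10-diisopropoxy-1-methoxy-3-methyl-6-oxo-6H-benzo[c]chromene-4-carboxylate
Product: 9 methyl 2-hydroxy-3-[2-(hydroxymethyl)-4,6-diisopropoxyphenyl]-4-methoxy-6-methylbenzoate
Conditions: LiBH4, THF, 0 °C; then aq. NH4Cl
Reagents that add atoms: none
Why: Hydride reduction of the strained, activated aryl ester (lactone) to a primary alcohol with release of the C8a phenoxide; the methyl ester has two ortho substituents and becomes an electron-rich salicylate phenoxide once the lactone opens, so it should be left, and the achiral hydride gives the now stable axis as the racemate.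

Step 7
Reactants: 9 methyl 2-hydroxy-3-[2-(hydroxymethyl)-4,6-diisopropoxyphenyl]-4-methoxy-6-methylbenzoate
Product: 10 methyl 3-[2-(hydroxymethyl)-4,6-diisopropoxyphenyl]-2-isopropoxy-4-methoxy-6-methylbenzoate
Conditions: 2-bromopropane, Cs2CO3, DMF, 60 °C
Reagents that add atoms: 2-bromopropane, CC(C)Br
Why: Williamson etherification in which only the phenol is deprotonated by carbonate, so the primary alcohol stays free; capping the oxygen on C8a prevents its attack on the benzylic carbon in steps 8 and 9.

Step 8
Reactants: 10 methyl 3-[2-(hydroxymethyl)-4,6-diisopropoxyphenyl]-2-isopropoxy-4-methoxy-6-methylbenzoate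
Product: 11 methyl 3-[2-(bromomethyl)-4,6-diisopropoxyphenyl]-2-isopropoxy-4-methoxy-6-methylbenzoate
Conditions: CBr4, PPh3, CH2Cl2, 0 °C
Reagents that add atoms: carbon tetrabromide, BrC(Br)(Br)Br
Why: Appel reaction of a primary benzylic alcohol under neutral conditions that leave esters and ethers intact.

Step 9
Reactants: 11 methyl 3-[2-(bromomethyl)-4,6-diisopropoxyphenyl]-2-isopropoxy-4-methoxy-6-methylbenzoate
Product: 12 methyl 3-(2,4-diisopropoxy-6-methylphenyl)-2-isopropoxy-4-methoxy-6-methylbenzoate
Conditions: NaBH4, DMSO, rt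
Reagents that add atoms: none
Why: SN2 displacement of the benzylic bromide by hydride from NaBH4 in DMSO, conditions under which the hindered methyl ester is not reduced; this sets the 5'-methyl group.

Step 10
Reactants: 12 methyl 3-(2,4-diisopropoxy-6-methylphenyl)-2-isopropoxy-4-methoxy-6-methylbenzoate
Product: 14 methyl 3-(3-formyl-4,6-diisopropoxy-2-methylphenyl)-2-isopropoxy-4-methoxy-6-methylbenzoate, via iminium salt 13 (not isolated)
Conditions: POCl3, DMF, 0 to 70 °C; then ice-water
Reagents that add atoms: N,N-dimethylformamide, CN(C)C=O; water, O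
Why: Vilsmeier–Haack formylation (electrophilic aromatic substitution) at C4a', which is para to the C7' isopropoxy and ortho to the C8a' isopropoxy group (the position at which 3,5-dialkoxytoluenes are formylated), whereas C8' is shielded between two ethers and ring A is deactivated by its ester.

Step 11
Reactants: 14 methyl 3-(3-formyl-4,6-diisopropoxy-2-methylphenyl)-2-isopropoxy-4-methoxy-6-methylbenzoate
Product: 15 4,6-diisopropoxy-3-[2-isopropoxy-6-methoxy-3-(methoxycarbonyl)-4-methylphenyl]-2-methylbenzoic acid
Conditions: NaClO2, NaH2PO4, 2-methyl-2-butene, t-BuOH/H2O, rt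
Reagents that add atoms: sodium chlorite, [Na+].[O-]Cl=O
Why: Pinnick oxidation of the aldehyde by chlorous acid; 2-methyl-2-butene removes hypochlorous acid before it can chlorinate the electron-rich rings.

Step 12
Reactants: 15 4,6-diisopropoxy-3-[2-isopropoxy-6-methoxy-3-(methoxycarbonyl)-4-methylphenyl]-2-methylbenzoic acid
Product: 16 dimethyl 2',4,6-triisopropoxy-6'-methoxy-2,4'-dimethylbiphenyl-3,3'-dicarboxylate
Conditions: MeI, K2CO3, DMF, rt
Reagents that add atoms: iodomethane, CI
Why: SN2 O-alkylation of the carboxylate, the standard esterification for a benzoic acid with two ortho substituents that resists acid-catalysed esterification.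

Step 13
Reactants: 16 dimethyl 2',4,6-triisopropoxy-6'-methoxy-2,4'-dimethylbiphenyl-3,3'-dicarboxylate
Product: 17 dimethyl 2',4,6-trihydroxy-6'-methoxy-2,4'-dimethylbiphenyl-3,3'-dicarboxylate
Conditions: BCl3 (excess), CH2Cl2, −78 to 0 °C; then H2O
Reagents that add atoms: none
Why: Lewis acid ether cleavage in which BCl3 coordinates the ether oxygens and the secondary alkyl groups leave as 2-chloropropane, fastest at the two positions chelated to ester carbonyls, while the unchelated aryl methyl ether and the methyl esters should survive at or below 0 °C.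

Step 14
Reactants: 17 dimethyl 2',4,6-trihydroxy-6'-methoxy-2,4'-dimethylbiphenyl-3,3'-dicarboxylate
Product: 18 dimethyl 6-(benzyloxy)-2',4-dihydroxy-6'-methoxy-2,4'-dimethylbiphenyl-3,3'-dicarboxylate
Conditions: BnBr (1.05 equiv), K2CO3, acetone, rt
Reagents that add atoms: benzyl bromide, BrCc1ccccc1
Why: Williamson etherification under weak base, selective for the C7' hydroxyl, which is para to the ring B ester, not hydrogen-bonded and therefore the most acidic phenol (as in the 4-O-alkylation of 2,4-dihydroxybenzoates); the two chelated hydroxyls needed for pyrone closure stay free and the C7' oxygen is masked against the ylide.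

Step 15
Reactants: 18 dimethyl 6-(benzyloxy)-2',4-dihydroxy-6'-methoxy-2,4'-dimethylbiphenyl-3,3'-dicarboxylate
Product: 20 7'-(benzyloxy)-4,4',7-trimethoxy-5,5'-dimethyl-8,6'-bicoumarin, via bis-phosphorane ester 19 (not isolated)
Conditions: Ph3P=C=C=O (3 equiv), toluene, reflux
Reagents that add atoms: ketenylidenetriphenylphosphorane, O=C=C=P(c1ccccc1)(c1ccccc1)c1ccccc1
Why: Each chelated phenol adds to the ketene of the ylide to give an aryl (triphenylphosphoranylidene)acetate, which closes a six-membered ring by intramolecular Wittig olefination of the neighbouring ester carbonyl so that the ester methoxy becomes the 4-methoxy group, the established route from methyl salicylates to 4-methoxycoumarins.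

Step 16
Reactants: 20 7'-(benzyloxy)-4,4',7-trimethoxy-5,5'-dimethyl-8,6'-bicoumarin
Product: 21 7'-hydroxy-4,4',7-trimethoxy-5,5'-dimethyl-8,6'-bicoumarin
Conditions: H2 (1 atm), Pd/C, EtOAc/MeOH, rt
Reagents that add atoms: none
Why: Hydrogenolysis of the aryl benzyl ether over palladium on carbon; the 3,4-double bonds of the 4-methoxycoumarins are enol ether bonds within a vinylogous carbonate and should not be reduced at 1 atm and room temperature.

**Compound list**
1 | methyl 3,5-dihydroxybenzoate | COC(=O)c1cc(O)cc(O)c1 | starting material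
2 | methyl 3,5-diisopropoxybenzoate | COC(=O)c1cc(OC(C)C)cc(OC(C)C)c1 | intermediate
3 | methyl 2-bromo-3,5-diisopropoxybenzoate | COC(=O)c1cc(OC(C)C)cc(OC(C)C)c1Br | intermediate
4 | 2-bromo-3,5-diisopropoxybenzoic acid | OC(=O)c1cc(OC(C)C)cc(OC(C)C)c1Br | intermediate
5 | methyl 2-hydroxy-4-methoxy-6-methylbenzoate | COC(=O)c1c(C)cc(OC)cc1O | starting material
6 | 2-bromo-3,5-diisopropoxybenzoyl chloride | ClC(=O)c1cc(OC(C)C)cc(OC(C)C)c1Br | intermediate
7 | methyl 2-[(2-bromo-3,5-diisopropoxybenzoyl)oxy]-4-methoxy-6-methylbenzoate | COC(=O)c1c(C)cc(OC)cc1OC(=O)c1cc(OC(C)C)cc(OC(C)C)c1Br | intermediate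
8 | methyl 8,10-diisopropoxy-1-methoxy-3-methyl-6-oxo-6H-benzo[c]chromene-4-carboxylate (racemic, labile axis) | COC(=O)c1c(C)cc(OC)c2c1OC(=O)c1cc(OC(C)C)cc(OC(C)C)c12 | intermediate
9 | methyl 2-hydroxy-3-[2-(hydroxymethyl)-4,6-diisopropoxyphenyl]-4-methoxy-6-methylbenzoate (racemic axis) | COC(=O)c1c(C)cc(OC)c(c1O)-c1c(CO)cc(OC(C)C)cc1OC(C)C | intermediate
10 | methyl 3-[2-(hydroxymethyl)-4,6-diisopropoxyphenyl]-2-isopropoxy-4-methoxy-6-methylbenzoate (racemic axis) | COC(=O)c1c(C)cc(OC)c(c1OC(C)C)-c1c(CO)cc(OC(C)C)cc1OC(C)C | intermediate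
11 | methyl 3-[2-(bromomethyl)-4,6-diisopropoxyphenyl]-2-isopropoxy-4-methoxy-6-methylbenzoate (racemic axis) | COC(=O)c1c(C)cc(OC)c(c1OC(C)C)-c1c(CBr)cc(OC(C)C)cc1OC(C)C | intermediate
12 | methyl 3-(2,4-diisopropoxy-6-methylphenyl)-2-isopropoxy-4-methoxy-6-methylbenzoate (racemic axis) | COC(=O)c1c(C)cc(OC)c(c1OC(C)C)-c1c(C)cc(OC(C)C)cc1OC(C)C | intermediate
13 | N,N-dimethyliminium chloride of aldehyde 14 (ArCH=NMe2+ Cl− at C4a') | COC(=O)c1c(C)cc(OC)c(c1OC(C)C)-c1c(C)c(C=[N+](C)C)c(OC(C)C)cc1OC(C)C.[Cl-] | intermediate
14 | methyl 3-(3-formyl-4,6-diisopropoxy-2-methylphenyl)-2-isopropoxy-4-methoxy-6-methylbenzoate (racemic axis) | COC(=O)c1c(C)cc(OC)c(c1OC(C)C)-c1c(C)c(C=O)c(OC(C)C)cc1OC(C)C | intermediate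
15 | 4,6-diisopropoxy-3-[2-isopropoxy-6-methoxy-3-(methoxycarbonyl)-4-methylphenyl]-2-methylbenzoic acid (racemic axis) | COC(=O)c1c(C)cc(OC)c(c1OC(C)C)-c1c(C)c(C(O)=O)c(OC(C)C)cc1OC(C)C | intermediate
16 | dimethyl 2',4,6-triisopropoxy-6'-methoxy-2,4'-dimethylbiphenyl-3,3'-dicarboxylate (racemic axis) | COC(=O)c1c(C)cc(OC)c(c1OC(C)C)-c1c(C)c(C(=O)OC)c(OC(C)C)cc1OC(C)C | intermediate
17 | dimethyl 2',4,6-trihydroxy-6'-methoxy-2,4'-dimethylbiphenyl-3,3'-dicarboxylate (racemic axis) | COC(=O)c1c(C)cc(OC)c(c1O)-c1c(C)c(C(=O)OC)c(O)cc1O | intermediate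
18 | dimethyl 6-(benzyloxy)-2',4-dihydroxy-6'-methoxy-2,4'-dimethylbiphenyl-3,3'-dicarboxylate (racemic axis) | COC(=O)c1c(C)cc(OC)c(c1O)-c1c(C)c(C(=O)OC)c(O)cc1OCc1ccccc1 | intermediate
19 | bis[(triphenylphosphoranylidene)acetate] of 18 (both chelated phenols acylated) | COC(=O)c1c(C)cc(OC)c(c1OC(=O)C=P(c2ccccc2)(c2ccccc2)c2ccccc2)-c1c(C)c(C(=O)OC)c(OC(=O)C=P(c2ccccc2)(c2ccccc2)c2ccccc2)cc1OCc1ccccc1 | intermediate
20 | 7'-(benzyloxy)-4,4',7-trimethoxy-5,5'-dimethyl-8,6'-bicoumarin (racemic axis) | COc1cc(C)c2c(OC)cc(=O)oc2c1-c1c(OCc3ccccc3)cc2oc(=O)cc(OC)c2c1C | intermediate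
21 | 7'-hydroxy-4,4',7-trimethoxy-5,5'-dimethyl-8,6'-bicoumarin (racemic axis) | COc1cc(C)c2c(OC)cc(=O)oc2c1-c1c(O)cc2oc(=O)cc(OC)c2c1C | target

**Step count**
Total: 16 steps. Longest linear sequence: 16 steps (1 to 21); starting material 5 enters at step 4.

**Steps most likely to fail**

Step 5. Palladation of the doubly flanked C8–H may be slow, so that protodebromination of the arylpalladium intermediate or carbonate-induced cleavage of the aryl ester outruns ring closure. The fallback sets out from 5 (with acid chloride 6) and returns at 8. Phenol 5 would be brominated at its only free ortho carbon by amine-directed ortho-bromination (N-bromosuccinimide, i-Pr2NH, CH2Cl2) to give methyl 3-bromo-2-hydroxy-4-methoxy-6-methylbenzoate F1. This would be acylated with 6 as in step 4 to give methyl 3-bromo-2-[(2-bromo-3,5-diisopropoxybenzoyl)oxy]-4-methoxy-6-methylbenzoate F2. Intramolecular reductive coupling of the two C–Br bonds with zerovalent nickel (Ni(cod)2, PPh3, DMF, 60 °C) would then close the same lactone without any C–H cleavage.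

Step 10. Electrophilic attack may be sluggish or misdirected: the Vilsmeier electrophile is weak and bulky, C4a' sits between a methyl and an isopropoxy group, and long heating could divert formylation to C8' or to C6 of ring A. The fallback sets out from 12 and returns at 14. Bromination with N-bromosuccinimide in MeCN at 0 °C (a small electrophile, directed para to the C7' oxygen) would give methyl 3-(3-bromo-4,6-diisopropoxy-2-methylphenyl)-2-isopropoxy-4-methoxy-6-methylbenzoate F3. Bromine–lithium exchange (n-BuLi, THF, −78 °C, at which the doubly ortho-substituted methyl ester is shielded from addition) and quenching with DMF would deliver aldehyde 14.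

Step 15. The second Wittig ring closure at the hindered ester carbonyls may be incomplete, stalling at a mono-coumarin that still carries a stabilised acyl ylide. The fallback sets out from 18 and returns at 20. Acetylation (Ac2O, pyridine, cat. DMAP) would give dimethyl 2',4-diacetoxy-6-(benzyloxy)-6'-methoxy-2,4'-dimethylbiphenyl-3,3'-dicarboxylate F4. Double intramolecular Claisen condensation of the acetate enolates onto the neighbouring esters (LiN(SiMe3)2, THF, −78 to 0 °C; then aq. HCl) would give 7'-(benzyloxy)-4,4'-dihydroxy-7-methoxy-5,5'-dimethyl-8,6'-bicoumarin F5. O-Methylation of the two 4-hydroxycoumarins (Me2SO4, K2CO3, acetone) would then give 20.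

Further compounds
F1 | step 5 | methyl 3-bromo-2-hydroxy-4-methoxy-6-methylbenzoate | COC(=O)c1c(C)cc(OC)c(Br)c1O
F2 | step 5 | methyl 3-bromo-2-[(2-bromo-3,5-diisopropoxybenzoyl)oxy]-4-methoxy-6-methylbenzoate | COC(=O)c1c(C)cc(OC)c(Br)c1OC(=O)c1cc(OC(C)C)cc(OC(C)C)c1Br
F3 | step 10 | methyl 3-(3-bromo-4,6-diisopropoxy-2-methylphenyl)-2-isopropoxy-4-methoxy-6-methylbenzoate | COC(=O)c1c(C)cc(OC)c(c1OC(C)C)-c1c(C)c(Br)c(OC(C)C)cc1OC(C)C
F4 | step 15 | dimethyl 2',4-diacetoxy-6-(benzyloxy)-6'-methoxy-2,4'-dimethylbiphenyl-3,3'-dicarboxylate | COC(=O)c1c(C)cc(OC)c(c1OC(C)=O)-c1c(C)c(C(=O)OC)c(OC(C)=O)cc1OCc1ccccc1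
F5 | step 15 | 7'-(benzyloxy)-4,4'-dihydroxy-7-methoxy-5,5'-dimethyl-8,6'-bicoumarin | COc1cc(C)c2c(O)cc(=O)oc2c1-c1c(OCc3ccccc3)cc2oc(=O)cc(O)c2c1C
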